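**Retrosynthetic overview**

- The target is traced back, through fluoride desilylation and enol O-methylation, to a 2-arylbenzofuran-3(2H)-one. Its O1–C2 bond comes from carbenoid O–H insertion of an α-diazo deoxybenzoin, itself made from a 2,4-dihydroxy-5-prenyl deoxybenzoin.
- The strategy rests on ring A (benzofuran numbering). C7a(O)–C7–C6(O)–C5(prenyl) is the four-carbon chain of a γ-prenylated acetoacetate, and C4 and C3a, with the C3 carbonyl on C3a, are the alkyne carbons of a terminal ynone that carries the ring B benzyl group.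
- Ring A is therefore cut at C4–C5 and C3a–C7a into a 1-methoxy-1,3-bis(trimethylsilyloxy)triene and a benzyl ethynyl ketone. The triene comes from methyl acetoacetate and prenyl bromide; the ynone comes from 2-hydroxy-4-methoxybenzaldehyde by silylation, one-carbon homologation, ethynylmagnesium bromide addition and oxidation.
- Order of ring formation: ring B is bought, ring A is built in step 9, and the furan ring is closed in step 12.

Key step: step 9

Remark on the chemistry: the ring B phenol is carried as a triisopropylsilyl ether instead of an acetal. Both phenols can then be freed by fluoride in one step with no acid next to the ortho-prenylphenol, and no activated O–CH2 hydrogen lies beside the carbenoid of step 12. Compound 5 is drawn as 2E and compound 10 is an E/Z mixture; neither geometry matters later.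

**Route**

Step 1
Reactants: 1 methyl acetoacetate; 2 1-bromo-3-methylbut-2-ene (prenyl bromide)
Product: 4 methyl 7-methyl-3-oxooct-6-enoate, via acetoacetate dianion 3 (not isolated)
Conditions: NaH, THF, 0 °C; n-BuLi, 0 °C; 2, 0 °C to rt; then 1 M aq HCl
Reagents that add atoms: none
Why: Dianion alkylation of a β-keto ester: the more basic terminal carbanion of 3 displaces the primary allylic bromide in an SN2 reaction, so the prenyl group is placed on the γ-carbon only.

Step 2
Reactants: 4 methyl 7-methyl-3-oxooct-6-enoate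
Product: 5 methyl (2E)-7-methyl-3-(trimethylsilyloxy)octa-2,6-dienoate
Conditions: Me3SiCl, Et3N, toluene, rt
Reagents that add atoms: chlorotrimethylsilane, C[Si](C)(C)Cl
Why: O-silylation of the enolised β-keto ester with Me3SiCl and Et3N is the standard first stage towards 1,3-bis(silyloxy)dienes; the new double bond becomes a single bond of the diene, so its geometry is irrelevant.

Step 3
Reactants: 5 methyl (2E)-7-methyl-3-(trimethylsilyloxy)octa-2,6-dienoate
Product: 7 (1Z,3Z)-1-methoxy-7-methyl-1,3-bis(trimethylsilyloxy)octa-1,3,6-triene, via lithium dienolate 6 (not isolated)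
Conditions: LiN(i-Pr)2, THF, −78 °C; Me3SiCl, −78 °C to rt; filtration under argon, used without chromatography
Reagents that add atoms: chlorotrimethylsilane, C[Si](C)(C)Cl
Why: γ-Deprotonation of the silyloxy enoate gives the extended dienolate 6, which is silylated on the ester oxygen (kinetic silyl ketene acetal formation); the 3Z isomer, with the alkyl chain pointing away from the diene backbone, is expected to predominate.

Step 4
Reactants: 8 2-hydroxy-4-methoxybenzaldehyde
Product: 9 4-methoxy-2-(triisopropylsilyloxy)benzaldehyde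
Conditions: i-Pr3SiCl, imidazole, DMF, rt
Reagents that add atoms: chlorotriisopropylsilane, CC(C)[Si](Cl)(C(C)C)C(C)C
Why: Imidazole-promoted silylation of a phenol; the triisopropylsilyl ether is robust towards the ylide, dilute acid, Grignard reagent and amidine base used later.

Step 5
Reactants: 9 4-methoxy-2-(triisopropylsilyloxy)benzaldehyde
Product: 10 4-methoxy-1-(2-methoxyethenyl)-2-(triisopropylsilyloxy)benzene (E/Z mixture)
Conditions: Ph3P(CH2OMe)Cl, KN(SiMe3)2, THF, 0 °C; then 9, 0 °C to rt
Reagents that add atoms: (methoxymethyl)triphenylphosphonium chloride, COC[P+](c1ccccc1)(c1ccccc1)c1ccccc1.[Cl-]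
Why: Wittig methoxymethylenation of an aromatic aldehyde, the usual first half of a one-carbon homologation.

Step 6
Reactants: 10 4-methoxy-1-(2-methoxyethenyl)-2-(triisopropylsilyloxy)benzene
Product: 11 [4-methoxy-2-(triisopropylsilyloxy)phenyl]acetaldehyde
Conditions: 2 M aq HCl, THF, 45 °C; crude aldehyde used at once
Reagents that add atoms: water, O
Why: Acid-catalysed enol ether hydrolysis (C-protonation, hemiacetal, loss of methanol) converges both isomers of 10 on the arylacetaldehyde, and the hindered aryl silyl ether tolerates dilute acid.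

Step 7
Reactants: 11 [4-methoxy-2-(triisopropylsilyloxy)phenyl]acetaldehyde; 12 ethynylmagnesium bromide
Product: 13 1-[4-methoxy-2-(triisopropylsilyloxy)phenyl]but-3-yn-2-ol (racemic)
Conditions: HC≡CMgBr, THF, −78 to 0 °C; then sat. aq NH4Cl
Reagents that add atoms: none
Why: 1,2-Addition of a weakly basic alkynyl Grignard reagent to an aldehyde, run cold to limit enolisation; the carbinol centre is racemic and is removed in step 8.

Step 8
Reactants: 13 1-[4-methoxy-2-(triisopropylsilyloxy)phenyl]but-3-yn-2-ol
Product: 14 1-[4-methoxy-2-(triisopropylsilyloxy)phenyl]but-3-yn-2-one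
Conditions: Dess–Martin periodinane, CH2Cl2, 0 °C to rt; used directly in step 9
Reagents that add atoms: none
Why: Dess–Martin oxidation of a propargylic alcohol proceeds without base, which avoids isomerisation or oligomerisation of the enolisable terminal ynone.

Step 9
Reactants: 7 (1Z,3Z)-1-methoxy-7-methyl-1,3-bis(trimethylsilyloxy)octa-1,3,6-triene; 14 1-[4-methoxy-2-(triisopropylsilyloxy)phenyl]but-3-yn-2-one
Product: 16 1-[2,4-dihydroxy-5-(3-methylbut-2-enyl)phenyl]-2-[4-methoxy-2-(triisopropylsilyloxy)phenyl]ethanone, via cyclohexadiene cycloadduct 15 (not isolated)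
Conditions: 7 (1.5 equiv), toluene, 20 to 80 °C; then MeOH, 10% aq citric acid, rt
Reagents that add atoms: none
Why: The electron-rich diene 7, whose largest HOMO coefficient lies on its alkyl-bearing terminal carbon, adds to the electron-poor alkyne of 14, whose LUMO is largest at the unsubstituted β-carbon, in a strongly asynchronous normal-demand Diels–Alder reaction, so C5 bonds to C4 and the ketene acetal carbon C7a to the acyl-bearing C3a; the same pairing results if the process is a Mukaiyama–Michael addition followed by Claisen-type closure. The closest known reaction type is the cycloaddition of 1-alkoxy-1,3-bis(silyloxy)butadienes with acetylenic esters and ketones, which gives resorcinols after loss of alcohol. Ring A, the only ring formed, is closed by this intermolecular [4+2] union, the second bond being C3a–C7a, and on work-up adduct 15 loses its silyl groups and expels methanol from C7a together with the hydrogen of C5 to become aromatic. The two sp3 centres of 15 vanish on aromatisation, so no stereocentre has to be controlled. The step needs regioselectivity, secured by the matched polarisation of diene and ynone, and cycloaddition in preference to attack of the central diene carbon on the ketone, favoured by the absence of a Lewis acid; the 3Z geometry of 7 keeps the alkyl chain outside the s-cis diene.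

Step 10
Reactants: 16 1-[2,4-dihydroxy-5-(3-methylbut-2-enyl)phenyl]-2-[4-methoxy-2-(triisopropylsilyloxy)phenyl]ethanone
Product: 17 1-[2-hydroxy-5-(3-methylbut-2-enyl)-4-(triisopropylsilyloxy)phenyl]-2-[4-methoxy-2-(triisopropylsilyloxy)phenyl]ethanone
Conditions: i-Pr3SiCl (1.1 equiv), imidazole, DMF, 0 °C to rt
Reagents that add atoms: chlorotriisopropylsilane, CC(C)[Si](Cl)(C(C)C)C(C)C
Why: Regioselective silylation of a 2,4-dihydroxyaryl ketone: the hydroxyl ortho to the carbonyl is held in a hydrogen bond, so the free hydroxyl at the future C6 reacts.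

Step 11
Reactants: 17 1-[2-hydroxy-5-(3-methylbut-2-enyl)-4-(triisopropylsilyloxy)phenyl]-2-[4-methoxy-2-(triisopropylsilyloxy)phenyl]ethanone
Product: 18 2-diazo-1-[2-hydroxy-5-(3-methylbut-2-enyl)-4-(triisopropylsilyloxy)phenyl]-2-[4-methoxy-2-(triisopropylsilyloxy)phenyl]ethanone
Conditions: p-ABSA, DBU, dry MeCN, 0 °C to rt
Reagents that add atoms: 4-acetamidobenzenesulfonyl azide, CC(=O)Nc1ccc(cc1)S(=O)(=O)N=[N+]=[N-]
Why: Regitz diazo transfer: DBU forms the aryl- and acyl-stabilised enolate of the benzyl ketone, which attacks the terminal nitrogen of the sulfonyl azide and releases the sulfonamide; the alkene and the silyl ethers are inert under these anhydrous conditions.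

Step 12
Reactants: 18 2-diazo-1-[2-hydroxy-5-(3-methylbut-2-enyl)-4-(triisopropylsilyloxy)phenyl]-2-[4-methoxy-2-(triisopropylsilyloxy)phenyl]ethanone
Product: 19 2-[4-methoxy-2-(triisopropylsilyloxy)phenyl]-5-(3-methylbut-2-enyl)-6-(triisopropylsilyloxy)-1-benzofuran-3(2H)-one (racemic)
Conditions: Rh2(OAc)4 (1 mol%), CH2Cl2, rt, argon
Reagents that add atoms: none
Why: Intramolecular carbenoid O–H insertion: the dirhodium tetraacetate-bound carbene is captured by the neighbouring phenol to form O1–C2 in a five-membered ring, faster than C–H insertion or cyclopropanation; the C2 centre is racemic and is lost in step 13.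

Step 13
Reactants: 19 2-[4-methoxy-2-(triisopropylsilyloxy)phenyl]-5-(3-methylbut-2-enyl)-6-(triisopropylsilyloxy)-1-benzofuran-3(2H)-one
Product: 20 3-methoxy-2-[4-methoxy-2-(triisopropylsilyloxy)phenyl]-5-(3-methylbut-2-enyl)-6-(triisopropylsilyloxy)-1-benzofuran
Conditions: Me2SO4, K2CO3, dry degassed acetone, argon, rt to 40 °C
Reagents that add atoms: dimethyl sulfate, COS(=O)(=O)OC
Why: Enolate O-alkylation: the enolate of 19 is an aromatic benzofuran-3-olate and a hard methylating agent reacts at oxygen to give the 3-methoxybenzofuran; air is excluded because such enolates oxidise readily at C2.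

Step 14
Reactants: 20 3-methoxy-2-[4-methoxy-2-(triisopropylsilyloxy)phenyl]-5-(3-methylbut-2-enyl)-6-(triisopropylsilyloxy)-1-benzofuran
Product: 21 2-(2-hydroxy-4-methoxyphenyl)-3-methoxy-5-(3-methylbut-2-enyl)-1-benzofuran-6-ol
Conditions: Bu4NF (2.5 equiv), AcOH, THF, 0 °C
Reagents that add atoms: none
Why: Fluoride-mediated cleavage of both aryl silyl ethers under buffered, acid-free conditions leaves the methyl ethers, the enol ether and the prenyl group untouched and avoids cyclisation of the prenyl chain onto the C6 phenol.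

**Compound list**

1 | methyl acetoacetate | COC(=O)CC(C)=O | starting material
2 | 1-bromo-3-methylbut-2-ene (prenyl bromide) | CC(C)=CCBr | starting material
3 | methyl acetoacetate dianion (sodium lithium salt) | [Li+].[Na+].[CH2-]C(=O)[CH-]C(=O)OC | intermediate
4 | methyl 7-methyl-3-oxooct-6-enoate | COC(=O)CC(=O)CCC=C(C)C | intermediate
5 | methyl (2E)-7-methyl-3-(trimethylsilyloxy)octa-2,6-dienoate | COC(=O)/C=C(\CCC=C(C)C)O[Si](C)(C)C | intermediate
6 | lithium dienolate of 5 | [Li+].CO/C([O-])=C/C(O[Si](C)(C)C)=C/CC=C(C)C | intermediate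
7 | (1Z,3Z)-1-methoxy-7-methyl-1,3-bis(trimethylsilyloxy)octa-1,3,6-triene | CO/C(O[Si](C)(C)C)=C/C(O[Si](C)(C)C)=C/CC=C(C)C | intermediate
8 | 2-hydroxy-4-methoxybenzaldehyde | COc1ccc(C=O)c(O)c1 | starting material
9 | 4-methoxy-2-(triisopropylsilyloxy)benzaldehyde | COc1ccc(C=O)c(O[Si](C(C)C)(C(C)C)C(C)C)c1 | intermediate
10 | 4-methoxy-1-(2-methoxyethenyl)-2-(triisopropylsilyloxy)benzene (E/Z mixture) | COC=Cc1ccc(OC)cc1O[Si](C(C)C)(C(C)C)C(C)C | intermediate
11 | [4-methoxy-2-(triisopropylsilyloxy)phenyl]acetaldehyde | O=CCc1ccc(OC)cc1O[Si](C(C)C)(C(C)C)C(C)C | intermediate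
12 | ethynylmagnesium bromide | C#C[Mg]Br | starting material
13 | 1-[4-methoxy-2-(triisopropylsilyloxy)phenyl]but-3-yn-2-ol (racemic) | C#CC(O)Cc1ccc(OC)cc1O[Si](C(C)C)(C(C)C)C(C)C | intermediate
14 | 1-[4-methoxy-2-(triisopropylsilyloxy)phenyl]but-3-yn-2-one | C#CC(=O)Cc1ccc(OC)cc1O[Si](C(C)C)(C(C)C)C(C)C | intermediate
15 | cyclohexa-1,4-diene cycloadduct of 7 and 14 (diastereomer mixture) | COC1(O[Si](C)(C)C)C=C(O[Si](C)(C)C)C(CC=C(C)C)C=C1C(=O)Cc1ccc(OC)cc1O[Si](C(C)C)(C(C)C)C(C)C | intermediate
16 | 1-[2,4-dihydroxy-5-(3-methylbut-2-enyl)phenyl]-2-[4-methoxy-2-(triisopropylsilyloxy)phenyl]ethanone | O=C(Cc1ccc(OC)cc1O[Si](C(C)C)(C(C)C)C(C)C)c1cc(CC=C(C)C)c(O)cc1O | intermediate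
17 | 1-[2-hydroxy-5-(3-methylbut-2-enyl)-4-(triisopropylsilyloxy)phenyl]-2-[4-methoxy-2-(triisopropylsilyloxy)phenyl]ethanone | O=C(Cc1ccc(OC)cc1O[Si](C(C)C)(C(C)C)C(C)C)c1cc(CC=C(C)C)c(O[Si](C(C)C)(C(C)C)C(C)C)cc1O | intermediate
18 | 2-diazo-1-[2-hydroxy-5-(3-methylbut-2-enyl)-4-(triisopropylsilyloxy)phenyl]-2-[4-methoxy-2-(triisopropylsilyloxy)phenyl]ethanone | [N-]=[N+]=C(C(=O)c1cc(CC=C(C)C)c(O[Si](C(C)C)(C(C)C)C(C)C)cc1O)c1ccc(OC)cc1O[Si](C(C)C)(C(C)C)C(C)C | intermediate
19 | 2-[4-methoxy-2-(triisopropylsilyloxy)phenyl]-5-(3-methylbut-2-enyl)-6-(triisopropylsilyloxy)-1-benzofuran-3(2H)-one (racemic) | O=C1c2cc(CC=C(C)C)c(O[Si](C(C)C)(C(C)C)C(C)C)cc2OC1c1ccc(OC)cc1O[Si](C(C)C)(C(C)C)C(C)C | intermediate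
20 | 3-methoxy-2-[4-methoxy-2-(triisopropylsilyloxy)phenyl]-5-(3-methylbut-2-enyl)-6-(triisopropylsilyloxy)-1-benzofuran | COc1ccc(-c2oc3cc(O[Si](C(C)C)(C(C)C)C(C)C)c(CC=C(C)C)cc3c2OC)c(O[Si](C(C)C)(C(C)C)C(C)C)c1 | intermediate
21 | 2-(2-hydroxy-4-methoxyphenyl)-3-methoxy-5-(3-methylbut-2-enyl)-1-benzofuran-6-ol | COc1ccc(-c2oc3cc(O)c(CC=C(C)C)cc3c2OC)c(O)c1 | target

**Step count**

Total: 14 steps. Longest linear sequence: 11 steps (steps 4 to 14, from 8).

**Steps most likely to fail**

1. Step 9. The enolisable terminal ynone may isomerise or oligomerise before it is trapped. The first adduct may close through the central diene carbon onto the ketone and give a salicylate-type ring. The silyloxy group may be expelled instead of methoxide on aromatisation, leaving a methyl ether at C7a. The fallback sets out from 7 and 11 and comes back at 17.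
   - Diene 7 would be heated with methyl propiolate in toluene and worked up as in step 9, passing through the cyclohexadiene cycloadduct F1 (not isolated), to give methyl 2,4-dihydroxy-5-(3-methylbut-2-enyl)benzoate F2. An ester dienophile cannot undergo the aldol-type closure.
   - Selective silylation of the unchelated hydroxyl (i-Pr3SiCl, imidazole, DMF) would give methyl 2-hydroxy-5-(3-methylbut-2-enyl)-4-(triisopropylsilyloxy)benzoate F3.
   - Aldehyde 11 would be oxidised (NaClO2, NaH2PO4, 2-methylbut-2-ene, t-BuOH–water) to [4-methoxy-2-(triisopropylsilyloxy)phenyl]acetic acid F4.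
   - The dianion of F4 (LiN(i-Pr)2, THF, −78 °C) would acylate the lithium phenoxide of F3 to give 3-[2-hydroxy-5-(3-methylbut-2-enyl)-4-(triisopropylsilyloxy)phenyl]-2-[4-methoxy-2-(triisopropylsilyloxy)phenyl]-3-oxopropanoic acid F5 (not isolated). This β-keto acid would lose carbon dioxide on mildly acidic work-up to give 17.

2. Step 11, together with the carbenoid closure of step 12. The chelated phenol may be deprotonated in place of the benzylic position, so that diazo transfer stalls. An aryl silyl ether may be lost under the amidine base. The carbenoid may be diverted to C–H insertion or alkene addition. The fallback sets out from 17 and comes back at 19.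
   - Me3SiOTf and Et3N in CH2Cl2 would convert 17 into the (Z)-trimethylsilyl enol ether with the phenol also silylated, (Z)-1-[5-(3-methylbut-2-enyl)-4-(triisopropylsilyloxy)-2-(trimethylsilyloxy)phenyl]-2-[4-methoxy-2-(triisopropylsilyloxy)phenyl]-1-(trimethylsilyloxy)ethene F6.
   - N-Bromosuccinimide in THF at −78 °C, which should attack the silyl enol ether far faster than the prenyl alkene or the arenes, would give after aqueous work-up 2-bromo-1-[2-hydroxy-5-(3-methylbut-2-enyl)-4-(triisopropylsilyloxy)phenyl]-2-[4-methoxy-2-(triisopropylsilyloxy)phenyl]ethanone F7.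
   - K2CO3 in acetone would close the furanone by intramolecular phenoxide displacement of bromide, the classical route to benzofuran-3(2H)-ones, giving 19.

3. Step 13. The ambident enolate may be methylated at C2 instead of oxygen, may be oxidised at C2 by adventitious air, or may take up a silyl group migrating from the ring B oxygen. The fallback sets out from 19 and comes back at 20, and uses no enolate.
   - Trimethyl orthoformate and a catalytic amount of pyridinium p-toluenesulfonate in methanol would convert the ketone into the dimethyl ketal, 3,3-dimethoxy-2-[4-methoxy-2-(triisopropylsilyloxy)phenyl]-5-(3-methylbut-2-enyl)-6-(triisopropylsilyloxy)-2,3-dihydro-1-benzofuran F8.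
   - On warming, F8 would lose methanol, driven by formation of the aromatic furan, to give 20.

**Further compounds**

F1 | step 9 | cyclohexa-1,4-diene cycloadduct of 7 and methyl propiolate | COC(=O)C1=CC(CC=C(C)C)C(O[Si](C)(C)C)=CC1(OC)O[Si](C)(C)C
F2 | step 9 | methyl 2,4-dihydroxy-5-(3-methylbut-2-enyl)benzoate | COC(=O)c1cc(CC=C(C)C)c(O)cc1O
F3 | step 9 | methyl 2-hydroxy-5-(3-methylbut-2-enyl)-4-(triisopropylsilyloxy)benzoate | COC(=O)c1cc(CC=C(C)C)c(O[Si](C(C)C)(C(C)C)C(C)C)cc1O
F4 | step 9 | [4-methoxy-2-(triisopropylsilyloxy)phenyl]acetic acid | OC(=O)Cc1ccc(OC)cc1O[Si](C(C)C)(C(C)C)C(C)C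
F5 | step 9 | 3-[2-hydroxy-5-(3-methylbut-2-enyl)-4-(triisopropylsilyloxy)phenyl]-2-[4-methoxy-2-(triisopropylsilyloxy)phenyl]-3-oxopropanoic acid | OC(=O)C(C(=O)c1cc(CC=C(C)C)c(O[Si](C(C)C)(C(C)C)C(C)C)cc1O)c1ccc(OC)cc1O[Si](C(C)C)(C(C)C)C(C)C
F6 | step 11 | (Z)-1-[5-(3-methylbut-2-enyl)-4-(triisopropylsilyloxy)-2-(trimethylsilyloxy)phenyl]-2-[4-methoxy-2-(triisopropylsilyloxy)phenyl]-1-(trimethylsilyloxy)ethene | C[Si](C)(C)O/C(=C\c1ccc(OC)cc1O[Si](C(C)C)(C(C)C)C(C)C)c1cc(CC=C(C)C)c(O[Si](C(C)C)(C(C)C)C(C)C)cc1O[Si](C)(C)C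
F7 | step 11 | 2-bromo-1-[2-hydroxy-5-(3-methylbut-2-enyl)-4-(triisopropylsilyloxy)phenyl]-2-[4-methoxy-2-(triisopropylsilyloxy)phenyl]ethanone | O=C(C(Br)c1ccc(OC)cc1O[Si](C(C)C)(C(C)C)C(C)C)c1cc(CC=C(C)C)c(O[Si](C(C)C)(C(C)C)C(C)C)cc1O
F8 | step 13 | 3,3-dimethoxy-2-[4-methoxy-2-(triisopropylsilyloxy)phenyl]-5-(3-methylbut-2-enyl)-6-(triisopropylsilyloxy)-2,3-dihydro-1-benzofuran | COC1(OC)C(c2ccc(OC)cc2O[Si](C(C)C)(C(C)C)C(C)C)Oc2cc(O[Si](C(C)C)(C(C)C)C(C)C)c(CC=C(C)C)cc21
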